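## Retrosynthetic overview

1. Labels: C1 = CHOAc, C2 = CH2, C3 = CHBr, C4 = CMe2, C5 = CHCl, C6 = ring alkene carbon, C7 = exocyclic CH, C8 = CH2Br; with the ring drawn C1→C6 clockwise, β is the face towards the viewer (C1 acetate and C3 bromine in the target) and α the opposite face (C5 chlorine). The strategy rests on the allylic C1 carbinol beside the exocyclic C6=C7 alkene of the single six-membered carbocycle C1–C6, which is the retron of a syn reductive coupling of a C6≡C7 alkyne with a C1 aldehyde.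
2. Key disconnection C1–C6: the only ring is closed in step 10 from the acyclic, halogen-free ynal 16 (nickel, carbene ligand, Et3SiH); this also sets C1 (oxygen trans to the C5 oxygen) and places C8 cis to C5.
3. Endgame (steps 11–18): Cl at C5, Br at C3 and OAc at C1 enter by substitution with inversion, in that order, then Br at C8. This order leaves only axial hydrogens on the β face when bromide attacks the neopentyl C3, and it delays the C1 ester, which would otherwise act as a neighbouring group at C3. Four ethers of graded lability make the order possible: 3,4-dimethoxybenzyl (DMB) on O5, 4-methoxybenzyl (PMB) on O3, triethylsilyl on O1 and tert-butyldiphenylsilyl (TBDPS) on O8.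
4. Ynal 16 (steps 1–9): (R)-pantolactone supplies C3–C6 and the C5 stereocentre; C7 comes from the Ohira–Bestmann reagent, C8 from formaldehyde, and C1–C2 with the C3 stereocentre from a Brown allylboration followed by alkene cleavage.
5. Ring order: one ring only, formed in step 10.

Key step: step 10

## Route

Step 1
Reactants: 1 (R)-pantolactone
Product: 2 (3R)-3-[(3,4-dimethoxybenzyl)oxy]-4,4-dimethyldihydrofuran-2(3H)-one
Conditions: 3,4-(MeO)2C6H3CH2OC(=NH)CCl3, CSA (cat.), CH2Cl2, 0 °C → rt
Reagents that add atoms: 3,4-dimethoxybenzyl 2,2,2-trichloroacetimidate, COc1ccc(COC(=N)C(Cl)(Cl)Cl)cc1OC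
Why: Acid-catalysed benzylation with a trichloroacetimidate etherifies the α-hydroxy lactone without base, so the enolisable C5 centre should keep its (R) configuration.

Step 2
Reactants: 2 (3R)-3-[(3,4-dimethoxybenzyl)oxy]-4,4-dimethyldihydrofuran-2(3H)-one
Product: 3 (3R)-3-[(3,4-dimethoxybenzyl)oxy]-4,4-dimethyltetrahydrofuran-2-ol (lactol, both anomers)
Conditions: i-Bu2AlH, CH2Cl2, −78 °C; aq. potassium sodium tartrate
Reagents that add atoms: none
Why: Partial reduction of a lactone with i-Bu2AlH stops at the aluminium hemiacetal at −78 °C and gives the lactol on work-up; the stereocentre is not involved.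

Step 3
Reactants: 3 (3R)-3-[(3,4-dimethoxybenzyl)oxy]-4,4-dimethyltetrahydrofuran-2-ol
Product: 4 (3S)-3-[(3,4-dimethoxybenzyl)oxy]-2,2-dimethylpent-4-yn-1-ol
Conditions: MeC(O)C(N2)P(O)(OMe)2, K2CO3, MeOH, 0 °C → rt
Reagents that add atoms: dimethyl (1-diazo-2-oxopropyl)phosphonate (Ohira–Bestmann reagent), CC(=O)C(=[N+]=[N-])P(=O)(OC)OC
Why: Ohira–Bestmann (Seyferth–Gilbert) homologation traps the open hydroxy aldehyde form of the lactol, and the diazoalkene loses N2 with 1,2-hydrogen shift to the terminal alkyne, which adds C7 and leaves C5 untouched (the descriptor becomes (S) only through the priority rules).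

Step 4
Reactants: 4 (3S)-3-[(3,4-dimethoxybenzyl)oxy]-2,2-dimethylpent-4-yn-1-ol
Product: 5 (3S)-3-[(3,4-dimethoxybenzyl)oxy]-2,2-dimethylpent-4-ynal
Conditions: Dess–Martin periodinane, CH2Cl2, 0 °C → rt
Reagents that add atoms: none
Why: Dess–Martin oxidation of the neopentyl primary alcohol gives an aldehyde without α-hydrogen, which can neither enolise nor eliminate.

Step 5
Reactants: 5 (3S)-3-[(3,4-dimethoxybenzyl)oxy]-2,2-dimethylpent-4-ynal; 6 allylmagnesium bromide
Product: 9 (4S,6S)-6-[(3,4-dimethoxybenzyl)oxy]-5,5-dimethyloct-1-en-7-yn-4-ol, via B-allyldiisopinocampheylborane 7 (not isolated), via borinate ester 8 (not isolated)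
Conditions: (−)-Ipc2BOMe [from (+)-α-pinene], Et2O, 0 °C → rt; then 5, −78 °C; NaOH, H2O2, 0 °C → rt
Reagents that add atoms: none
Why: Brown allylboration through a closed chair transition state: the allylborane made from the (+)-α-pinene-derived borinate should deliver allyl to the Si face of the α-quaternary aldehyde under reagent control, setting C3 as (S), anti to the C5 oxygen, and alkaline peroxide frees the alcohol from borinate 8.

Step 6
Reactants: 9 (4S,6S)-6-[(3,4-dimethoxybenzyl)oxy]-5,5-dimethyloct-1-en-7-yn-4-ol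
Product: 10 (4S,6S)-6-[(3,4-dimethoxybenzyl)oxy]-4-[(4-methoxybenzyl)oxy]-5,5-dimethyloct-1-en-7-yne
Conditions: NaH, 4-MeOC6H4CH2Cl, Bu4NI (cat.), DMF, 0 °C → rt
Reagents that add atoms: 4-methoxybenzyl chloride, COc1ccc(CCl)cc1
Why: Williamson etherification of the hindered sodium alkoxide with a reactive benzylic chloride under iodide catalysis; neither stereocentre is touched.

Step 7
Reactants: 10 (4S,6S)-6-[(3,4-dimethoxybenzyl)oxy]-4-[(4-methoxybenzyl)oxy]-5,5-dimethyloct-1-en-7-yne; 11 formaldehyde (as paraformaldehyde)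
Product: 13 (4S,6S)-4-[(3,4-dimethoxybenzyl)oxy]-6-[(4-methoxybenzyl)oxy]-5,5-dimethylnon-8-en-2-yn-1-ol, via lithium acetylide 12 (not isolated)
Conditions: n-BuLi, THF, −78 °C; (CH2O)n, −78 °C → rt; H2O
Reagents that add atoms: none
Why: Deprotonation of the terminal alkyne and 1,2-addition of the lithium acetylide to formaldehyde (carbonyl alkynylation) adds C8 as the propargylic alcohol.

Step 8
Reactants: 13 (4S,6S)-4-[(3,4-dimethoxybenzyl)oxy]-6-[(4-methoxybenzyl)oxy]-5,5-dimethylnon-8-en-2-yn-1-ol
Product: 14 tert-butyldiphenylsilyl ether of 13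
Conditions: t-BuPh2SiCl, imidazole, CH2Cl2, rt
Reagents that add atoms: tert-butyl(chloro)diphenylsilane, CC(C)(C)[Si](Cl)(c1ccccc1)c1ccccc1
Why: Imidazole-mediated silylation of the unhindered primary alcohol gives an acid- and oxidant-stable silyl ether that is carried to step 17.

Step 9
Reactants: 14 tert-butyldiphenylsilyl ether of 13
Product: 16 (3S,5S)-8-[(tert-butyldiphenylsilyl)oxy]-5-[(3,4-dimethoxybenzyl)oxy]-3-[(4-methoxybenzyl)oxy]-4,4-dimethyloct-6-ynal, via vicinal diol 15 (not isolated)
Conditions: OsO4 (cat.), NaIO4, 2,6-lutidine, dioxane/H2O, rt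
Reagents that add atoms: osmium tetroxide, O=[Os](=O)(=O)=O (passes on the oxygen that ends on C1; re-formed by sodium periodate, [Na+].[O-]I(=O)(=O)=O, and water, O)
Why: Lemieux–Johnson oxidation: OsO4 dihydroxylates the terminal alkene far faster than the internal alkyne and NaIO4 cleaves diol 15 to the aldehyde, while the electron-rich benzyl ethers, which ozone would attack, survive.

Step 10
Reactants: 16 (3S,5S)-8-[(tert-butyldiphenylsilyl)oxy]-5-[(3,4-dimethoxybenzyl)oxy]-3-[(4-methoxybenzyl)oxy]-4,4-dimethyloct-6-ynal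
Product: 17 cyclised triethylsilyl ether (1α-OSiEt3; 3α-OPMB; 5β-ODMB; 4,4-dimethyl; exocyclic C6=C7 with C8H2OTBDPS cis to C5)
Conditions: Ni(COD)2 (cat.), 1,3-dimesitylimidazol-2-ylidene (cat.), Et3SiH, THF, rt, slow addition of 16 at high dilution
Reagents that add atoms: triethylsilane, CC[SiH](CC)CC
Why: Zerovalent nickel carrying the carbene ligand couples the C6≡C7 alkyne and the C1 aldehyde oxidatively to an oxanickelacyclopentene (new C1–C6 bond, nickel bound to C7 and to the C1 oxygen), Et3SiH cleaves the Ni–O bond by σ-bond metathesis and C–H reductive elimination at C7 releases the silyl ether, so hydrogen and the C1–C6 bond add syn across the alkyne and C8 ends up cis to C5. The closest known reaction type is the nickel-catalysed reductive cyclisation of ynals with trialkylsilanes, established for 2-alkylidenecycloalkanol silyl ethers with five- and six-membered rings. The single ring, the six-membered carbocycle C1–C6, closes in the exo mode at the alkyne (6-exo-dig sense): C1 bonds to the proximal alkyne carbon C6 and C7 stays outside the ring. The new stereocentre C1 is set by the chair-like metallacycle, in which the C5 ether stands pseudo-axial to escape allylic 1,3-strain with C8, the C3 ether is equatorial and the C1–O bond lies in the plane of the nickelacycle, so that C1–O should come out trans to C5–O and cis to C3–O (1α). The step needs ring closure to outpace silane reduction of the aldehyde or alkyne alone and intermolecular coupling, and it needs a single alkene geometry; the 1,7-disposition of the two partners, the gem-dimethyl group at C4, slow addition at high dilution and the absence of carbon–halogen bonds secure the first, the syn mechanism secures the second.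

Step 11
Reactants: 17 cyclised triethylsilyl ether (1α-OSiEt3; 3α-OPMB; 5β-ODMB)
Product: 18 C5 allylic alcohol (1α-OSiEt3; 3α-OPMB; 5β-OH; C8H2OTBDPS)
Conditions: DDQ (1.1 equiv), CH2Cl2/aq. Na2HPO4–NaH2PO4 (pH 7), 0 °C
Reagents that add atoms: none
Why: Oxidative cleavage of a benzylic ether by DDQ (hydride abstraction, then hydrolysis of the oxocarbenium ion): the 3,4-dimethoxybenzyl ether is oxidised faster than the 4-methoxybenzyl ether at C3, and the buffered two-phase medium should spare both silyl ethers.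

Step 12
Reactants: 18 C5 allylic alcohol (1α-OSiEt3; 3α-OPMB; 5β-OH)
Product: 19 C5 chloride (1α-OSiEt3; 3α-OPMB; 5α-Cl; C8H2OTBDPS)
Conditions: PPh3, Cl3CC(O)CCl3, CH2Cl2, −20 → 0 °C
Reagents that add atoms: hexachloroacetone, ClC(Cl)(Cl)C(=O)C(Cl)(Cl)Cl
Why: Appel-type deoxychlorination with PPh3 and hexachloroacetone, a reagent pair known to turn allylic alcohols into chlorides with inversion and little allylic transposition: chloride displaces the axial C5 oxyphosphonium group from the α face (SN2), the bulky silyloxymethyl group on C7 disfavouring SN2′ attack, so that C5 should become the α-chloride.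

Step 13
Reactants: 19 C5 chloride (1α-OSiEt3; 3α-OPMB; 5α-Cl)
Product: 20 C3 alcohol (1α-OSiEt3; 3α-OH; 5α-Cl; C8H2OTBDPS)
Conditions: DDQ (1.5 equiv), CH2Cl2/aq. Na2HPO4–NaH2PO4 (pH 7), 0 °C → rt
Reagents that add atoms: none
Why: DDQ cleavage of the remaining 4-methoxybenzyl ether; the silyl ethers, the alkene and the allylic chloride are inert to the buffered oxidant.

Step 14
Reactants: 20 C3 alcohol (1α-OSiEt3; 3α-OH; 5α-Cl)
Product: 21 C3 bromide (1α-OSiEt3; 3β-Br; 5α-Cl; C8H2OTBDPS)
Conditions: CBr4, PPh3, 2,6-lutidine, toluene, 0 → 50 °C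
Reagents that add atoms: carbon tetrabromide, BrC(Br)(Br)Br
Why: Appel bromination with inversion at C3: in 20 the groups at C1, C3 and C5 are all α and equatorial, so bromide meets only axial hydrogens on the β face, and the silyl ether at C1, unlike an ester, cannot take part as a neighbouring group.

Step 15
Reactants: 21 C3 bromide (1α-OSiEt3; 3β-Br; 5α-Cl)
Product: 22 C1 allylic alcohol (1α-OH; 3β-Br; 5α-Cl; C8H2OTBDPS)
Conditions: PPTS (cat.), MeOH/CH2Cl2, 0 °C
Reagents that add atoms: none
Why: Acid-catalysed methanolysis of the triethylsilyl ether, which is far more labile than the tert-butyldiphenylsilyl ether; the halides are inert to PPTS.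

Step 16
Reactants: 22 C1 allylic alcohol (1α-OH; 3β-Br; 5α-Cl)
Product: 23 C1 acetate (1β-OAc; 3β-Br; 5α-Cl; C8H2OTBDPS)
Conditions: PPh3, DIAD, AcOH, THF, 0 °C → rt
Reagents that add atoms: acetic acid, CC(=O)O
Why: Mitsunobu esterification with inversion at C1: in the chair with axial C5–Cl and equatorial C3–Br the C1 oxyphosphonium group is axial and aligned with the alkene π system, and acetate displaces it from the β face to give the 1β-acetate of the target.

Step 17
Reactants: 23 C1 acetate (1β-OAc; 3β-Br; 5α-Cl; C8H2OTBDPS)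
Product: 24 C8 allylic alcohol (1β-OAc; 3β-Br; 5α-Cl; C8H2OH)
Conditions: HF·pyridine, pyridine, THF, 0 °C → rt
Reagents that add atoms: none
Why: Fluoride-induced desilylation with buffered HF·pyridine, which is not basic enough to cause elimination of the halides or acyl transfer.

Step 18
Reactants: 24 C8 allylic alcohol (1β-OAc; 3β-Br; 5α-Cl; C8H2OH)
Product: 25 (1S,3R,5R)-5-bromo-2-[(Z)-2-bromoethylidene]-3-chloro-4,4-dimethylcyclohexyl acetate (target CNP0362553.1)
Conditions: CBr4, PPh3, CH2Cl2, −20 → 0 °C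
Reagents that add atoms: carbon tetrabromide, BrC(Br)(Br)Br
Why: Appel bromination of the primary allylic alcohol (SN2 at C8, no stereocentre and no allylic shift involved) should give the target.

## Compound list

1 | (R)-pantolactone | CC1(C)COC(=O)[C@@H]1O | starting material
2 | (3R)-3-[(3,4-dimethoxybenzyl)oxy]-4,4-dimethyldihydrofuran-2(3H)-one | CC1(C)COC(=O)[C@@H]1OCc1ccc(OC)c(OC)c1 | intermediate
3 | (3R)-3-[(3,4-dimethoxybenzyl)oxy]-4,4-dimethyltetrahydrofuran-2-ol (both anomers) | CC1(C)COC(O)[C@@H]1OCc1ccc(OC)c(OC)c1 | intermediate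
4 | (3S)-3-[(3,4-dimethoxybenzyl)oxy]-2,2-dimethylpent-4-yn-1-ol | OCC(C)(C)[C@@H](OCc1ccc(OC)c(OC)c1)C#C | intermediate
5 | (3S)-3-[(3,4-dimethoxybenzyl)oxy]-2,2-dimethylpent-4-ynal | O=CC(C)(C)[C@@H](OCc1ccc(OC)c(OC)c1)C#C | intermediate
6 | allylmagnesium bromide | C=CC[Mg]Br | starting material
7 | B-allyldiisopinocampheylborane, isopinocampheyl groups from (+)-α-pinene (not isolated) | C=CCB([C@@H]1C[C@@H]2C[C@@H](C2(C)C)[C@H]1C)[C@@H]1C[C@@H]2C[C@@H](C2(C)C)[C@H]1C | intermediate
8 | diisopinocampheylborinate ester of 9 (not isolated) | C=CC[C@H](OB([C@@H]1C[C@@H]2C[C@@H](C2(C)C)[C@H]1C)[C@@H]1C[C@@H]2C[C@@H](C2(C)C)[C@H]1C)C(C)(C)[C@@H](OCc1ccc(OC)c(OC)c1)C#C | intermediate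
9 | (4S,6S)-6-[(3,4-dimethoxybenzyl)oxy]-5,5-dimethyloct-1-en-7-yn-4-ol | C=CC[C@H](O)C(C)(C)[C@@H](OCc1ccc(OC)c(OC)c1)C#C | intermediate
10 | (4S,6S)-6-[(3,4-dimethoxybenzyl)oxy]-4-[(4-methoxybenzyl)oxy]-5,5-dimethyloct-1-en-7-yne | C=CC[C@H](OCc1ccc(OC)cc1)C(C)(C)[C@@H](OCc1ccc(OC)c(OC)c1)C#C | intermediate
11 | formaldehyde (used as paraformaldehyde) | C=O | starting material
12 | lithium acetylide of 10 (not isolated) | C=CC[C@H](OCc1ccc(OC)cc1)C(C)(C)[C@@H](OCc1ccc(OC)c(OC)c1)C#C[Li] | intermediate
13 | (4S,6S)-4-[(3,4-dimethoxybenzyl)oxy]-6-[(4-methoxybenzyl)oxy]-5,5-dimethylnon-8-en-2-yn-1-ol | C=CC[C@H](OCc1ccc(OC)cc1)C(C)(C)[C@@H](OCc1ccc(OC)c(OC)c1)C#CCO | intermediate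
14 | tert-butyldiphenylsilyl ether of 13 | C=CC[C@H](OCc1ccc(OC)cc1)C(C)(C)[C@@H](OCc1ccc(OC)c(OC)c1)C#CCO[Si](c1ccccc1)(c1ccccc1)C(C)(C)C | intermediate
15 | terminal vicinal diol from 14, both epimers at the new carbinol carbon (not isolated) | OCC(O)C[C@H](OCc1ccc(OC)cc1)C(C)(C)[C@@H](OCc1ccc(OC)c(OC)c1)C#CCO[Si](c1ccccc1)(c1ccccc1)C(C)(C)C | intermediate
16 | (3S,5S)-8-[(tert-butyldiphenylsilyl)oxy]-5-[(3,4-dimethoxybenzyl)oxy]-3-[(4-methoxybenzyl)oxy]-4,4-dimethyloct-6-ynal (key-step precursor) | O=CC[C@H](OCc1ccc(OC)cc1)C(C)(C)[C@@H](OCc1ccc(OC)c(OC)c1)C#CCO[Si](c1ccccc1)(c1ccccc1)C(C)(C)C | intermediate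
17 | cyclised triethylsilyl ether: 1α-OSiEt3, 3α-OPMB, 5β-ODMB, 4,4-dimethyl, exocyclic C6=C7 with C8H2OTBDPS cis to C5 (key-step product) | CC[Si](CC)(CC)O[C@@H]1C[C@H](OCc2ccc(OC)cc2)C(C)(C)[C@@H](OCc2ccc(OC)c(OC)c2)/C1=C\CO[Si](c1ccccc1)(c1ccccc1)C(C)(C)C | intermediate
18 | C5 allylic alcohol: 1α-OSiEt3, 3α-OPMB, 5β-OH, C8H2OTBDPS | CC[Si](CC)(CC)O[C@@H]1C[C@H](OCc2ccc(OC)cc2)C(C)(C)[C@@H](O)/C1=C\CO[Si](c1ccccc1)(c1ccccc1)C(C)(C)C | intermediate
19 | C5 chloride: 1α-OSiEt3, 3α-OPMB, 5α-Cl, C8H2OTBDPS | CC[Si](CC)(CC)O[C@@H]1C[C@H](OCc2ccc(OC)cc2)C(C)(C)[C@H](Cl)/C1=C\CO[Si](c1ccccc1)(c1ccccc1)C(C)(C)C | intermediate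
20 | C3 alcohol: 1α-OSiEt3, 3α-OH, 5α-Cl, C8H2OTBDPS | CC[Si](CC)(CC)O[C@@H]1C[C@H](O)C(C)(C)[C@H](Cl)/C1=C\CO[Si](c1ccccc1)(c1ccccc1)C(C)(C)C | intermediate
21 | C3 bromide: 1α-OSiEt3, 3β-Br, 5α-Cl, C8H2OTBDPS | CC[Si](CC)(CC)O[C@@H]1C[C@@H](Br)C(C)(C)[C@H](Cl)/C1=C\CO[Si](c1ccccc1)(c1ccccc1)C(C)(C)C | intermediate
22 | C1 allylic alcohol: 1α-OH, 3β-Br, 5α-Cl, C8H2OTBDPS | O[C@@H]1C[C@@H](Br)C(C)(C)[C@H](Cl)/C1=C\CO[Si](c1ccccc1)(c1ccccc1)C(C)(C)C | intermediate
23 | C1 acetate: 1β-OAc, 3β-Br, 5α-Cl, C8H2OTBDPS | CC(=O)O[C@H]1C[C@@H](Br)C(C)(C)[C@H](Cl)/C1=C\CO[Si](c1ccccc1)(c1ccccc1)C(C)(C)C | intermediate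
24 | C8 allylic alcohol: 1β-OAc, 3β-Br, 5α-Cl, C8H2OH | CC(=O)O[C@H]1C[C@@H](Br)C(C)(C)[C@H](Cl)/C1=C\CO | intermediate
25 | (1S,3R,5R)-5-bromo-2-[(Z)-2-bromoethylidene]-3-chloro-4,4-dimethylcyclohexyl acetate (IUPAC locants; in the C1–C8 labels 1β-OAc, 3β-Br, 5α-Cl, C8 cis to C5) | CC(=O)O[C@H]1C[C@@H](Br)C(C)(C)[C@H](Cl)/C1=C\CBr | target

## Step count and risk

Total step count: 18. Longest linear sequence: 18 steps (from 1 to 25).

Steps most likely to fail:

Step 14 (bromination at C3). Backside attack at the neopentyl C3 may be slower than a 1,2-shift of a C4 substituent or ring bond onto the activated carbinol carbon, than elimination, or than loss of the C1 silyl ether at the temperature needed. Fallback: setting out from 20, Tf2O and pyridine in CH2Cl2 at −30 °C give the C3 trifluoromethanesulfonate F1. Bu4NBr in toluene at 0 °C → rt then displaces it with inversion, and the sequence comes back to the route at 21. A discrete sulfonate with a soluble bromide in a non-ionising solvent replaces phosphonium ion-pair collapse and should react at low temperature.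

Step 12 (chlorination at C5). Chloride may attack C7 with shift of the double bond into the ring (allylic transposition), or the activated allylic alcohol may ionise, which would erode regio- and stereochemistry; the axial methyl group on C4, anti to the leaving group, also slows direct displacement. Fallback: setting out from 18, MsCl and 2,4,6-collidine in DMF at 0 °C give the C5 methanesulfonate F2, which is displaced in the same flask by LiCl with inversion, returning at 19. A free, small chloride in a dipolar aprotic solvent favours bimolecular displacement at C5 over ion-pair return to C7.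

Step 10 (key step). The silane may reduce the aldehyde or the alkyne separately, or the ynal may oligomerise, before the nickelacycle forms; facial control at C1 could also be incomplete. Fallback: setting out from 16, hydrogen-mediated reductive cyclisation with the cationic rhodium complex Rh(COD)2OTf and 2,2′-bis(diphenylphosphino)biphenyl under H2 (1 atm) in ClCH2CH2Cl at rt forms the same C1–C6 bond through an oxarhodacyclopentene without any silane. It should give the free allylic alcohol F3 with the same alkene geometry; Et3SiCl and imidazole in CH2Cl2 then give 17, where the route is rejoined.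

Further compounds
F1 | step 14 | C3 trifluoromethanesulfonate of 20 (1α-OSiEt3, 3α-OTf, 5α-Cl, C8H2OTBDPS) | CC[Si](CC)(CC)O[C@@H]1C[C@H](OS(=O)(=O)C(F)(F)F)C(C)(C)[C@H](Cl)/C1=C\CO[Si](c1ccccc1)(c1ccccc1)C(C)(C)C
F2 | step 12 | C5 methanesulfonate of 18 (1α-OSiEt3, 3α-OPMB, 5β-OMs, C8H2OTBDPS) | CC[Si](CC)(CC)O[C@@H]1C[C@H](OCc2ccc(OC)cc2)C(C)(C)[C@@H](OS(C)(=O)=O)/C1=C\CO[Si](c1ccccc1)(c1ccccc1)C(C)(C)C
F3 | step 10 | free C1 allylic alcohol corresponding to 17 (1α-OH, 3α-OPMB, 5β-ODMB, C8H2OTBDPS) | O[C@@H]1C[C@H](OCc2ccc(OC)cc2)C(C)(C)[C@@H](OCc2ccc(OC)c(OC)c2)/C1=C\CO[Si](c1ccccc1)(c1ccccc1)C(C)(C)C
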